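**Plan**

- Chain atoms are numbered C1′ (ring CH2) to C24′. The hydroquinone is traced back to the quinone and then to a tetramethoxybenzene ring (C–O changes only); the chain is then cut at C12′–C13′ and last at the aryl–C1′ bond.
- C12′ and C13′ are the two allylic CH2 carbons between the C10′=C11′ and C14′=C15′ alkenes, at the midpoint of the C30 chain. Each half is therefore a farnesyl unit, and a sulfonyl group on C13′ makes one half the nucleophile.
- Forward: farnesol gives farnesyl bromide, which is used twice, once for farnesyl phenyl sulfone and once to farnesylate the brominated tetramethoxytoluene ring. The aryl half is then oxidised at its terminal E-methyl group and brominated.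
- The halves are joined by sulfone carbanion alkylation, the sulfone is removed reductively, and oxidative demethylation followed by dithionite reduction gives the hydroquinone. No ring is formed; the benzene ring is bought.
- Stereochemistry: the target has no stereocentre. The 2′E, 6′E, 14′E and 18′E alkenes come from (2E,6E)-farnesol, the 10′E geometry is fixed when SeO2 selects the E-methyl group in step 5, and the transient C13′ centre is racemic and later erased.

Key step: step 7

Remark: (2E,6E)-farnesol, 2,3,4,5-tetramethoxytoluene and sodium benzenesulfinate are taken as commercial; the four aryl methyl ethers serve as the only protecting groups.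

**Route**

Step 1
Reactants: 1 (2E,6E)-3,7,11-trimethyldodeca-2,6,10-trien-1-ol ((2E,6E)-farnesol)
Product: 2 (2E,6E)-1-bromo-3,7,11-trimethyldodeca-2,6,10-triene (farnesyl bromide)
Conditions: PBr3 (0.4 equiv), Et2O, −10 to 0 °C
Reagents that add atoms: phosphorus tribromide, BrP(Br)Br
Why: The primary allylic alcohol is activated as a phosphite ester and displaced by bromide (PBr3 bromination, SN2), which at low temperature should give the primary bromide without allylic transposition and leave the 2E and 6E alkenes untouched.

Step 2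
Reactants: 2 (2E,6E)-1-bromo-3,7,11-trimethyldodeca-2,6,10-triene; 3 sodium benzenesulfinate
Product: 4 [(2E,6E)-3,7,11-trimethyldodeca-2,6,10-trienyl]sulfonylbenzene (farnesyl phenyl sulfone)
Conditions: DMF, rt
Reagents that add atoms: none
Why: S-Alkylation of the sulfinate anion by a primary allylic bromide (SN2 at the CH2Br carbon in a dipolar aprotic solvent) should give the sulfone directly, with no alkene geometry at stake.

Step 3
Reactants: 5 1,2,3,4-tetramethoxy-5-methylbenzene (2,3,4,5-tetramethoxytoluene)
Product: 6 1-bromo-2,3,4,5-tetramethoxy-6-methylbenzene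
Conditions: N-bromosuccinimide, MeCN, 0 °C to rt
Reagents that add atoms: N-bromosuccinimide, O=C1CCC(=O)N1Br
Why: Electrophilic aromatic bromination of this very electron-rich arene can occur only at the single unsubstituted ring carbon, so one regioisomer is expected.

Step 4
Reactants: 6 1-bromo-2,3,4,5-tetramethoxy-6-methylbenzene; 2 (2E,6E)-1-bromo-3,7,11-trimethyldodeca-2,6,10-triene
Product: 8 1-[(2E,6E)-3,7,11-trimethyldodeca-2,6,10-trienyl]-2,3,4,5-tetramethoxy-6-methylbenzene, via arylmagnesium bromide 7 (not isolated)
Conditions: Mg, THF, reflux; then 2, CuBr·SMe2 (5 mol %), THF, −20 to 0 °C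
Reagents that add atoms: none
Why: Magnesium insertion gives the aryl Grignard reagent, and allylic substitution catalysed by monovalent copper should take place at the CH2Br carbon of 2, because the other allyl terminus is fully substituted, with the 2E geometry retained.

Step 5
Reactants: 8 1-[(2E,6E)-3,7,11-trimethyldodeca-2,6,10-trienyl]-2,3,4,5-tetramethoxy-6-methylbenzene
Product: 9 (2E,6E,10E)-2,6,10-trimethyl-12-(2,3,4,5-tetramethoxy-6-methylphenyl)dodeca-2,6,10-trien-1-ol
Conditions: SeO2 (cat.), t-BuOOH, salicylic acid (cat.), CH2Cl2, 0 °C to rt, stopped at partial conversion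
Reagents that add atoms: tert-butyl hydroperoxide, CC(C)(C)OO (terminal oxygen source); selenium dioxide, O=[Se]=O (catalytic oxygen carrier)
Why: SeO2 allylic oxidation (ene reaction followed by [2,3]-sigmatropic shift, t-BuOOH as terminal oxidant) is expected to attack the most accessible, terminal trisubstituted alkene at its E-methyl group, which sets the 10′E geometry of the hydroxymethyl-bearing alkene.

Step 6
Reactants: 9 (2E,6E,10E)-2,6,10-trimethyl-12-(2,3,4,5-tetramethoxy-6-methylphenyl)dodeca-2,6,10-trien-1-ol
Product: 10 1-[(2E,6E,10E)-12-bromo-3,7,11-trimethyldodeca-2,6,10-trienyl]-2,3,4,5-tetramethoxy-6-methylbenzene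
Conditions: PBr3 (0.4 equiv), Et2O, −10 °C; used directly
Reagents that add atoms: phosphorus tribromide, BrP(Br)Br
Why: PBr3 bromination of the primary allylic alcohol (SN2 on the phosphite ester) at low temperature should give the E-allylic bromide without transposition, and the aryl methyl ethers and alkenes are inert to it.

Step 7
Reactants: 4 [(2E,6E)-3,7,11-trimethyldodeca-2,6,10-trienyl]sulfonylbenzene; 10 1-[(2E,6E,10E)-12-bromo-3,7,11-trimethyldodeca-2,6,10-trienyl]-2,3,4,5-tetramethoxy-6-methylbenzene
Product: 12 racemic 1-[(2E,6E,10E,14E,18E)-13-(benzenesulfonyl)-3,7,11,15,19,23-hexamethyltetracosa-2,6,10,14,18,22-hexaenyl]-2,3,4,5-tetramethoxy-6-methylbenzene, via lithiated sulfone 11 (not isolated)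
Conditions: n-BuLi (1.0 equiv, 4 in slight excess), THF, −78 °C; then 10, THF, −78 to −20 °C
Reagents that add atoms: none
Why: n-BuLi removes a proton from the CH2 flanked by the sulfonyl group and the C2=C3 alkene of 4, and the α-sulfonyl allyllithium 11 displaces bromide from the primary allylic carbon of 10 by direct SN2 attack, forming the C12′–C13′ bond. The closest known reaction type is the alkylation of an allylic sulfone carbanion with an allylic halide, the standard sulfone coupling for head-to-tail polyprenyl chains. No ring is closed. The new stereocentre at C13′ forms without any controlling element, so 12 is expected as a racemate, which does not matter because that carbon becomes a CH2 group in step 8. The step needs bond formation at the sulfur-bearing carbon of the ambident anion and at the CH2Br carbon of the electrophile; charge localisation next to sulfur and the fully substituted remote termini (C3 of 4 and C11′ of 10) secure both. Monoalkylation and intact E-alkenes are expected because the remaining α-hydrogen of 12 is hindered, only one equivalent of base is present at low temperature and no alkene is made or broken.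

Step 8
Reactants: 12 racemic 1-[(2E,6E,10E,14E,18E)-13-(benzenesulfonyl)-3,7,11,15,19,23-hexamethyltetracosa-2,6,10,14,18,22-hexaenyl]-2,3,4,5-tetramethoxy-6-methylbenzene
Product: 13 1-[(2E,6E,10E,14E,18E)-3,7,11,15,19,23-hexamethyltetracosa-2,6,10,14,18,22-hexaenyl]-2,3,4,5-tetramethoxy-6-methylbenzene
Conditions: LiBHEt3 (2.5 equiv), PdCl2(dppp) (5 mol %; dppp = Ph2P(CH2)3PPh2), THF, 0 °C
Reagents that add atoms: none
Why: LiBHEt3 reduces the divalent palladium precatalyst to zerovalent palladium, which ionises the allylic C–S bond to a π-allylpalladium sulfinate, and hydride is then delivered to the less substituted terminus C13′, so the C14′=C15′ alkene should stay in place and E while the stereocentre is erased (palladium-catalysed reductive desulfonylation of an allylic sulfone).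

Step 9
Reactants: 13 1-[(2E,6E,10E,14E,18E)-3,7,11,15,19,23-hexamethyltetracosa-2,6,10,14,18,22-hexaenyl]-2,3,4,5-tetramethoxy-6-methylbenzene
Product: 14 2-[(2E,6E,10E,14E,18E)-3,7,11,15,19,23-hexamethyltetracosa-2,6,10,14,18,22-hexaenyl]-5,6-dimethoxy-3-methylcyclohexa-2,5-diene-1,4-dione (ubiquinone-6)
Conditions: Ce(NH4)2(NO3)6 (2.5 equiv), MeCN/H2O, 0 °C
Reagents that add atoms: water, O
Why: Tetravalent cerium takes two electrons from the electron-rich ring and water attacks the only para pair of methoxy-bearing carbons (those flanking the methyl and prenyl substituents), expelling two molecules of methanol to give the 2,3-dimethoxy-1,4-benzoquinone (oxidative demethylation), while the isolated alkenes are harder to oxidise than the ring.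

Step 10
Reactants: 14 ubiquinone-6
Product: 15 2-[(2E,6E,10E,14E,18E)-3,7,11,15,19,23-hexamethyltetracosa-2,6,10,14,18,22-hexaenyl]-5,6-dimethoxy-3-methylbenzene-1,4-diol (ubiquinol-6)
Conditions: Na2S2O4, Et2O/H2O, rt, under argon
Reagents that add atoms: none
Why: Dithionite is a mild two-electron reductant that should convert the 1,4-benzoquinone into the hydroquinone without touching the alkenes or the methyl ethers (quinone to hydroquinone reduction); the product is kept under argon because it reoxidises in air.

**Compound list**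

1 | (2E,6E)-3,7,11-trimethyldodeca-2,6,10-trien-1-ol ((2E,6E)-farnesol) | OC/C=C(\C)CC/C=C(\C)CCC=C(C)C | starting material
2 | (2E,6E)-1-bromo-3,7,11-trimethyldodeca-2,6,10-triene | BrC/C=C(\C)CC/C=C(\C)CCC=C(C)C | intermediate
3 | sodium benzenesulfinate | [Na+].[O-]S(=O)c1ccccc1 | starting material
4 | [(2E,6E)-3,7,11-trimethyldodeca-2,6,10-trienyl]sulfonylbenzene | O=S(=O)(C/C=C(\C)CC/C=C(\C)CCC=C(C)C)c1ccccc1 | intermediate
5 | 1,2,3,4-tetramethoxy-5-methylbenzene (2,3,4,5-tetramethoxytoluene) | Cc1cc(OC)c(OC)c(OC)c1OC | starting material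
6 | 1-bromo-2,3,4,5-tetramethoxy-6-methylbenzene | COc1c(OC)c(C)c(Br)c(OC)c1OC | intermediate
7 | (2,3,4,5-tetramethoxy-6-methylphenyl)magnesium bromide | COc1c(OC)c(C)c([Mg]Br)c(OC)c1OC | intermediate (not isolated)
8 | 1-[(2E,6E)-3,7,11-trimethyldodeca-2,6,10-trienyl]-2,3,4,5-tetramethoxy-6-methylbenzene | COc1c(OC)c(C)c(C/C=C(\C)CC/C=C(\C)CCC=C(C)C)c(OC)c1OC | intermediate
9 | (2E,6E,10E)-2,6,10-trimethyl-12-(2,3,4,5-tetramethoxy-6-methylphenyl)dodeca-2,6,10-trien-1-ol | COc1c(OC)c(C)c(C/C=C(\C)CC/C=C(\C)CC/C=C(\C)CO)c(OC)c1OC | intermediate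
10 | 1-[(2E,6E,10E)-12-bromo-3,7,11-trimethyldodeca-2,6,10-trienyl]-2,3,4,5-tetramethoxy-6-methylbenzene | COc1c(OC)c(C)c(C/C=C(\C)CC/C=C(\C)CC/C=C(\C)CBr)c(OC)c1OC | intermediate
11 | [(2E,6E)-1-lithio-3,7,11-trimethyldodeca-2,6,10-trienyl]sulfonylbenzene (lithiated sulfone, configurationally labile at the carbanion) | [Li]C(/C=C(\C)CC/C=C(\C)CCC=C(C)C)S(=O)(=O)c1ccccc1 | intermediate (not isolated)
12 | racemic 1-[(2E,6E,10E,14E,18E)-13-(benzenesulfonyl)-3,7,11,15,19,23-hexamethyltetracosa-2,6,10,14,18,22-hexaenyl]-2,3,4,5-tetramethoxy-6-methylbenzene (one enantiomer drawn) | COc1c(OC)c(C)c(C/C=C(\C)CC/C=C(\C)CC/C=C(\C)C[C@@H](/C=C(\C)CC/C=C(\C)CCC=C(C)C)S(=O)(=O)c2ccccc2)c(OC)c1OC | intermediate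
13 | 1-[(2E,6E,10E,14E,18E)-3,7,11,15,19,23-hexamethyltetracosa-2,6,10,14,18,22-hexaenyl]-2,3,4,5-tetramethoxy-6-methylbenzene | COc1c(OC)c(C)c(C/C=C(\C)CC/C=C(\C)CC/C=C(\C)CC/C=C(\C)CC/C=C(\C)CCC=C(C)C)c(OC)c1OC | intermediate
14 | 2-[(2E,6E,10E,14E,18E)-3,7,11,15,19,23-hexamethyltetracosa-2,6,10,14,18,22-hexaenyl]-5,6-dimethoxy-3-methylcyclohexa-2,5-diene-1,4-dione (ubiquinone-6) | COC1=C(OC)C(=O)C(C/C=C(\C)CC/C=C(\C)CC/C=C(\C)CC/C=C(\C)CC/C=C(\C)CCC=C(C)C)=C(C)C1=O | intermediate
15 | 2-[(2E,6E,10E,14E,18E)-3,7,11,15,19,23-hexamethyltetracosa-2,6,10,14,18,22-hexaenyl]-5,6-dimethoxy-3-methylbenzene-1,4-diol (ubiquinol-6) | COc1c(O)c(C)c(C/C=C(\C)CC/C=C(\C)CC/C=C(\C)CC/C=C(\C)CC/C=C(\C)CCC=C(C)C)c(O)c1OC | target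

**Step count and risks**

Total step count: 10. Longest linear sequence: 8 steps (steps 1 or 3, then 4 to 10); step 2 is the side branch that supplies sulfone 4.

Steps most likely to fail:

1. Step 5. The allylic oxidation may lose site selectivity, attacking an internal alkene or the doubly activated ArCH2 position. It may also over-oxidise to the enal or stall at low conversion. The fallback cleaves the terminal alkene and rebuilds it, setting out from 8.
   - N-Bromosuccinimide in aqueous THF at 0 °C should add HOBr selectively to the terminal isopropylidene alkene, giving racemic (6E,10E)-3-bromo-2,6,10-trimethyl-12-(2,3,4,5-tetramethoxy-6-methylphenyl)dodeca-6,10-dien-2-ol F1.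
   - K2CO3 in methanol should close it to racemic 2,2-dimethyl-3-[(3E,7E)-3,7-dimethyl-9-(2,3,4,5-tetramethoxy-6-methylphenyl)nona-3,7-dienyl]oxirane F2.
   - HIO4 in aqueous THF should cleave the epoxide to (4E,8E)-4,8-dimethyl-10-(2,3,4,5-tetramethoxy-6-methylphenyl)deca-4,8-dienal F3.
   - A Wittig reaction with the stabilised ylide Ph3P=C(CH3)CO2Et should give ethyl (2E,6E,10E)-2,6,10-trimethyl-12-(2,3,4,5-tetramethoxy-6-methylphenyl)dodeca-2,6,10-trienoate F4, with the E geometry expected of a stabilised ylide.
   - i-Bu2AlH at −78 °C should reduce the ester to 9, where the fallback rejoins the route.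

2. Step 8. Hydride may be delivered to the more substituted terminus of the π-allylpalladium intermediate, or that intermediate may equilibrate before reduction; either would move or isomerise the C14′=C15′ alkene. The fallback replaces the palladium hydride substitution by single-electron cleavage of the C–S bond: 12 is treated with lithium in ethylamine at −78 °C for a short time and quenched. The allyl anion should be protonated at the less substituted C13′, and the aryl methyl ethers should survive at this temperature. It sets out from 12 and comes back at 13, and makes no new compound (entry F0).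

3. Step 7. The lithiated sulfone may act as a base towards the sensitive allylic bromide (loss of HBr to a diene) or alkylate incompletely, and attack at a remote allyl terminus is a lesser risk. The fallback forms the same C12′–C13′ bond with a non-basic allylmetal and no sulfone. It sets out from 1 and 10 and comes back at 13, so step 8 is no longer needed.
   - PPh3 in CCl4 (Appel reaction) should convert 1 into (2E,6E)-1-chloro-3,7,11-trimethyldodeca-2,6,10-triene F5.
   - Reactive barium (from BaI2 and lithium biphenylide, THF, −78 °C) should insert to give [(2E,6E)-3,7,11-trimethyldodeca-2,6,10-trienyl]barium chloride F6.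
   - Addition of 10 at −78 °C should give 13 by α,α′-selective allyl–allyl cross-coupling with retention of alkene geometry.

**Further compounds**

F1 | step 5 | racemic (6E,10E)-3-bromo-2,6,10-trimethyl-12-(2,3,4,5-tetramethoxy-6-methylphenyl)dodeca-6,10-dien-2-ol | COc1c(OC)c(C)c(C/C=C(\C)CC/C=C(\C)CCC(Br)C(C)(C)O)c(OC)c1OC
F2 | step 5 | racemic 2,2-dimethyl-3-[(3E,7E)-3,7-dimethyl-9-(2,3,4,5-tetramethoxy-6-methylphenyl)nona-3,7-dienyl]oxirane | COc1c(OC)c(C)c(C/C=C(\C)CC/C=C(\C)CCC2OC2(C)C)c(OC)c1OC
F3 | step 5 | (4E,8E)-4,8-dimethyl-10-(2,3,4,5-tetramethoxy-6-methylphenyl)deca-4,8-dienal | COc1c(OC)c(C)c(C/C=C(\C)CC/C=C(\C)CCC=O)c(OC)c1OC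
F4 | step 5 | ethyl (2E,6E,10E)-2,6,10-trimethyl-12-(2,3,4,5-tetramethoxy-6-methylphenyl)dodeca-2,6,10-trienoate | COc1c(OC)c(C)c(C/C=C(\C)CC/C=C(\C)CC/C=C(\C)C(=O)OCC)c(OC)c1OC
F0 | step 8 | none | none
F5 | step 7 | (2E,6E)-1-chloro-3,7,11-trimethyldodeca-2,6,10-triene | ClC/C=C(\C)CC/C=C(\C)CCC=C(C)C
F6 | step 7 | [(2E,6E)-3,7,11-trimethyldodeca-2,6,10-trienyl]barium chloride | Cl[Ba]C/C=C(\C)CC/C=C(\C)CCC=C(C)C
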